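The route fixes the diaryl ether oxygen to ring A while that ring is still a cyclohexanone. SN2 displacement on 2-chlorocyclohexanone by the phenoxide of tetrabromoguaiacol (ring B, its OH masked as OMe) gives racemic 2-(2,3,4,5-tetrabromo-6-methoxyphenoxy)cyclohexan-1-one, the precursor. Excess bromine then, in one operation, dehydrogenates the ketone ring to the phenol and places Br at C2 and C4. The step exploits the substitution pattern of ring A: the C1 hydroxyl sits next to the C6 ether oxygen, and the two bromines occupy exactly the ortho (C2) and para (C4) carbons that an enol or a phenol offers to electrophilic bromine. BBr3 demethylation of ring B finishes the synthesis.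

Key step: step 3

Remark on the chemistry: the target has no stereocentre and no hindered axis, so it is treated as achiral. The only stereocentre on the way (C2 of the cyclohexanone) is carried as the racemate and is erased on aromatization.

Step 1
Reactants: 1 guaiacol (2-methoxyphenol)
Product: 3 2,3,4,5-tetrabromo-6-methoxyphenol (tetrabromoguaiacol), via 2,3,4-tribromo-6-methoxyphenol 2 (not isolated)
Conditions: Br2 (4.5 equiv), Fe powder (cat.), AcOH, 20 → 70 °C; aq. NaHSO3
Reagents that add atoms: bromine, BrBr
Why: Exhaustive electrophilic aromatic bromination, in which the OH (para and ortho) and the OMe (para) direct three fast substitutions to give 2, and the last C–H, ortho to OMe and still activated, should be substituted by the excess of Br2 on warming, the bisulfite wash returning any ipso-brominated dienone to the phenol.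

Step 2
Reactants: 3 2,3,4,5-tetrabromo-6-methoxyphenol; 4 2-chlorocyclohexanone (racemic)
Product: 5 2-(2,3,4,5-tetrabromo-6-methoxyphenoxy)cyclohexan-1-one (racemic)
Conditions: K2CO3 (1.5 equiv), DMF, 60 °C
Reagents that add atoms: none
Why: Williamson-type SN2 O-alkylation of a phenoxide by a carbonyl-activated alpha-chloroketone, in which the acidic phenol is fully ionized by carbonate, the fully substituted ring allows no C-alkylation, and the weakly basic phenoxide should favour substitution over Favorskii or elimination pathways; the new stereocentre forms as the racemate and is of no consequence.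

Step 3
Reactants: 5 2-(2,3,4,5-tetrabromo-6-methoxyphenoxy)cyclohexan-1-one (racemic)
Product: 7 2,4-dibromo-6-(2,3,4,5-tetrabromo-6-methoxyphenoxy)phenol, via 2-(2,3,4,5-tetrabromo-6-methoxyphenoxy)phenol 6 (not isolated)
Conditions: Br2 (4.1 equiv, in portions), glacial AcOH, 20 → 80 °C (HBr vented to a scrubber); aq. NaHSO3
Reagents that add atoms: bromine, BrBr
Why: HBr-catalysed enolization, bromination alpha to the carbonyl and thermal loss of HBr, run twice over, should take the ketone ring to a cyclohexadienone that tautomerizes to phenol 6, which the remaining two equivalents of Br2 substitute at C2 and C4 by electrophilic aromatic substitution. The closest known reaction type is the halogen-mediated dehydrogenative aromatization of cyclohexanones (bromination–dehydrobromination) followed by ortho/para bromination of the phenol formed. No ring is closed and no stereocentre is created; the racemic centre of 5 becomes an sp2 carbon. The step needs site selectivity on ring A, and the substrate supplies it in two ways: the enol and dienol carbons of the ketone ring are the future ortho and para carbons, so any early bromination there ends where bromine is wanted, and in 6 the free OH directs far more strongly than the electron-poor aryloxy group. C3 and C5 are meta to OH and flanked by bromine, so holding Br2 near four equivalents should stop the sequence at the dibromide. Ring B has no C–H and its oxygen is capped as OMe, so it can neither be brominated nor add to the ketone (a path that would lead toward a dibenzodioxin), and the anhydrous medium protects the alpha-aryloxy ketone from hydrolytic loss of the aryloxy group.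

Step 4
Reactants: 7 2,4-dibromo-6-(2,3,4,5-tetrabromo-6-methoxyphenoxy)phenol
Product: 9 2,3,4,5-tetrabromo-6-(3,5-dibromo-2-hydroxyphenoxy)phenol (target), via bis(dibromoboryl) ether 8 (not isolated)
Conditions: BBr3 (3 equiv), CH2Cl2, −78 → 20 °C; then H2O, 0 °C
Reagents that add atoms: none
Why: Lewis-acid cleavage of an aryl methyl ether, in which boron coordinates the OMe oxygen and bromide attacks the methyl group by SN2 while the free phenol is held as its aryloxyborane, both B–O bonds being hydrolysed on cold aqueous work-up; the diaryl ether and the aryl bromides are inert, and the non-basic, cold work-up avoids base-induced ring closure of the ortho-hydroxy/ortho'-bromo diaryl ether to a dibenzodioxin.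

Compound list
1 | guaiacol (2-methoxyphenol) | COc1ccccc1O | starting material
2 | 2,3,4-tribromo-6-methoxyphenol (4,5,6-tribromoguaiacol) | COc1cc(Br)c(Br)c(Br)c1O | intermediate (not isolated)
3 | 2,3,4,5-tetrabromo-6-methoxyphenol (tetrabromoguaiacol) | COc1c(Br)c(Br)c(Br)c(Br)c1O | intermediate
4 | 2-chlorocyclohexanone (racemic) | O=C1CCCCC1Cl | starting material
5 | 2-(2,3,4,5-tetrabromo-6-methoxyphenoxy)cyclohexan-1-one (racemic) | COc1c(Br)c(Br)c(Br)c(Br)c1OC1CCCCC1=O | intermediate
6 | 2-(2,3,4,5-tetrabromo-6-methoxyphenoxy)phenol | COc1c(Br)c(Br)c(Br)c(Br)c1Oc1ccccc1O | intermediate (not isolated)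
7 | 2,4-dibromo-6-(2,3,4,5-tetrabromo-6-methoxyphenoxy)phenol | COc1c(Br)c(Br)c(Br)c(Br)c1Oc1cc(Br)cc(Br)c1O | intermediate
8 | bis(dibromoboryl) ether of the target (both phenolic oxygens bound to BBr2) | BrB(Br)Oc1c(Br)cc(Br)cc1Oc1c(OB(Br)Br)c(Br)c(Br)c(Br)c1Br | intermediate (not isolated)
9 | 2,3,4,5-tetrabromo-6-(3,5-dibromo-2-hydroxyphenoxy)phenol | Oc1c(Br)cc(Br)cc1Oc1c(O)c(Br)c(Br)c(Br)c1Br | target

Total step count: 4
Longest linear sequence: 4 steps (1 → 3 → 5 → 7 → 9)

Steps most likely to fail

Step 3. Three things may go wrong. Bromination at the ether-bearing carbon may be followed by ionization and loss of the aryloxy group. Dehydrobromination may stall at non-aromatic bromoenones. HBr may cleave the methyl ether before the ring is aromatic. The fallback gives up the cyclohexanone surrogate and makes the aryl–oxygen bond by SNAr. It sets out from 3 and returns at 7. Phenol 3 and 2-fluorobenzaldehyde (Cs2CO3, DMA, 120 °C) should give 2-(2,3,4,5-tetrabromo-6-methoxyphenoxy)benzaldehyde F1. Baeyer–Villiger (Dakin-type) oxidation with mCPBA in CH2Cl2 should give 2-(2,3,4,5-tetrabromo-6-methoxyphenoxy)phenyl formate F2. Hydrolysis with dilute aqueous HCl in THF at 20 °C should give phenol 6, now isolated. Bromination with Br2 (2.05 equiv) in AcOH at 20 °C, directed ortho and para by the free OH, should give 7.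

Step 2. The hindered, weakly nucleophilic phenoxide may displace chloride too slowly, so that base-induced self-condensation, dehydrochlorination or Favorskii rearrangement of the chloroketone consumes the electrophile. The fallback replaces the alpha-haloketone by an epoxide and adjusts the oxidation level afterwards. It sets out from 3 and returns at 5. Phenol 3 and cyclohexene oxide (cat. K2CO3, DMF, 100 °C) should give, by anti opening, trans-2-(2,3,4,5-tetrabromo-6-methoxyphenoxy)cyclohexan-1-ol F3 as the racemate. Oxidation with Dess–Martin periodinane in CH2Cl2 should give ketone 5.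

Step 1. The bromination may stall at the tribromide 2, or forcing conditions may cause HBr-mediated O-demethylation. The fallback installs the methyl group last on a ring that is already perbrominated. It sets out not from 1 but from purchased 3,4,5,6-tetrabromobenzene-1,2-diol F4 and returns at 3. Mono-O-methylation of the mono-anion (MeI 1.0 equiv, Li2CO3 1.0 equiv, DMF, 40 °C) should give 3. Any dimethyl ether is removed by extraction of the acidic phenol into aqueous base.

Further compounds
F1 | step 3 | 2-(2,3,4,5-tetrabromo-6-methoxyphenoxy)benzaldehyde | COc1c(Br)c(Br)c(Br)c(Br)c1Oc1ccccc1C=O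
F2 | step 3 | 2-(2,3,4,5-tetrabromo-6-methoxyphenoxy)phenyl formate | COc1c(Br)c(Br)c(Br)c(Br)c1Oc1ccccc1OC=O
F3 | step 2 | trans-2-(2,3,4,5-tetrabromo-6-methoxyphenoxy)cyclohexan-1-ol (racemic, one enantiomer drawn) | COc1c(Br)c(Br)c(Br)c(Br)c1O[C@@H]1CCCC[C@H]1O
F4 | step 1 | 3,4,5,6-tetrabromobenzene-1,2-diol (tetrabromocatechol) | Oc1c(O)c(Br)c(Br)c(Br)c1Br
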